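(The readings were computed from invented constants.)

The midnight run stalled where the autumn run did not: by 3.00 min its starting material stood at 65.5 %, while that of the autumn run had fallen to 26.0 % by the same time. Each starting material that reacts takes one coupling partner, and each double product takes a second, so the concentration of coupling partner enters the rate of both steps. The gap between the runs is read by the partner ratio, coupling partner charged per starting material charged: 0.500 in teal, against 1.00 in green and 2.00 in ochre. Below one, coupling partner is the limiting reagent and starting material has a floor, one minus the ratio. For midnight that floor is 64.3 %, just under its last reading.

| flask | starting material | coupling partner | remark | time |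
|---|---|---|---|---|
| autumn | 0.59 M | 1 M | run made earlier |  |
| midnight | 2.8 M | 1 M | run made earlier |  |
| ochre | 0.50 M | 1.00 M |  | 4.0 min |
| green | 1.0 M | 1.00 M |  | 4.0 min |
| teal | 2.0 M | 1.00 M |  | 4.0 min |

| run | time / min | double product / % | starting material / % |
|---|---|---|---|
| autumn | 0.667 | 0.7 | 69.4 |
| autumn | 1.33 | 1.9 | 49.1 |
| autumn | 2.00 | 5.0 | 37.2 |
| autumn | 3.00 | 6.5 | 26.0 |
| midnight | 0.250 | 0 | 87.7 |
| midnight | 0.500 | 0 | 80.4 |
| midnight | 1.33 | 0.2 | 70.3 |
| midnight | 3.00 | 1.2 | 65.5 |

(each reading ± 0.5 percentage points)

- "hardly changes" means that all values lie within two and a half points (for a concentration: within two and a half percent of the largest)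

- [double product] at the end for ochre, green, teal, in this order
- the shape of the row from first to last (rises, then falls / hardly changes / falls, then rises / rises all the way / falls all the way)

Two extreme flasks can be solved in the head. With the ratio far above one, coupling partner stays near its charge, both steps are pseudo-first-order, each percentage is the same at any charge, and double product in molar terms grows in proportion to the starting material charged. With the ratio far below one, coupling partner is consumed early, mostly by starting material, which outnumbers first product, so a larger charge leaves less double product. Ochre, green and teal straddle a ratio of one, so the row should first rise and then fall. The readings point the same way: at 3.00 min the autumn run holds 0.0384 M of double product and the midnight run 0.0336 M, close together from charges far apart. The reckoning here commits to a top near green, without a firm height.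

The forecast gives 0.054 M, 0.06 M and 0.043 M, a row that rises, then falls, in its words: “The row therefore peaks in the middle, though the differences are modest.”

The flasks give 0.0588 M, 0.0658 M and 0.0428 M, a row that rises, then falls, and the forecast stands within its margin.

    starting material + coupling partner → first product (k = 0.0107 L mol⁻¹ s⁻¹)
    coupling partner + first product → double product (k = 0.00149 L mol⁻¹ s⁻¹)
    coupling partner + double product → tris adduct (k = 1.94 × 10⁻⁴ L mol⁻¹ s⁻¹)
    coupling partner + tris adduct → tetra adduct (k = 0.0545 L mol⁻¹ s⁻¹)

Teal shows the ratio at work. With a ratio of 0.500 the floor of teal is 50.0 %, and at 40.0 min its starting material rests at 52.3 % with coupling partner at 0 %. The shrinking supply of coupling partner holds the double product of teal down: the same teal run with coupling partner held at its charge gives 0.392 M instead of 0.0428 M.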